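Numbering: ring C1 (C=O), C2=C3, C4 (CHOH), C5 (C–OH); side chain C1′ (CHOAc), C2′–C15′.
Cuts, in retrosynthetic order: the acetate C–O; C2=C3 (ring-closing metathesis); C3–C4 (vinyl Grignard on an aldehyde); C1–C5 (ester enolate aldol with acrolein); C2′=C3′ (Wittig, then hydrogenation).
Enabling feature: C2=C3 is an unsubstituted ring alkene whose carbons sit on C1 and C4, both bonded to the quaternary C5, so the cyclopentenone opens to two vinyl arms on one carbon. The C5–O/C1′–O diol, flanked by C4 and C2′, is the four-carbon skeleton of L-tartaric acid.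
Forward: the tartrate acetonide is desymmetrised, the chain is joined, the C1 arm and then the C4 arm are put on the dioxolane, and the cyclopentenone (the only ring made) closes by metathesis. Ketal hydrolysis, acetylation and desilylation finish.
Stereochemistry: C1′ is a tartrate carbon; C5 is rebuilt on the dioxolane enolate with acrolein entering anti to the tetradecyl group; C4 comes from Felkin-type vinyl addition to the aldehyde on C5.

Key step: step 13

Remark on the chemistry: the C1 carbinol made in step 6 is carried as a mixture of epimers until it is oxidised in step 12 and is written without configuration in 11, 12, 13, 15, 16 and 17; commercial dimethyl 2,3-O-isopropylidene-L-tartrate serves as the tartaric acid source.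

Step 1
Reactants: 1 dimethyl (4R,5R)-2,2-dimethyl-1,3-dioxolane-4,5-dicarboxylate
Product: 2 methyl (4R,5S)-5-(hydroxymethyl)-2,2-dimethyl-1,3-dioxolane-4-carboxylate
Conditions: NaBH4 (0.6 equiv), MeOH, 0 °C → rt
Reagents that add atoms: none
Why: Borohydride reduction of an activated α-alkoxy ester with a deficit of hydride should stop largely at the mono-alcohol; the two esters of the C2-symmetric diester are homotopic, so one product forms, the diol is washed out with water, unreacted 1 is recycled and no stereocentre is touched.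

Step 2
Reactants: 2 methyl (4R,5S)-5-(hydroxymethyl)-2,2-dimethyl-1,3-dioxolane-4-carboxylate
Product: 3 methyl (4R,5R)-5-formyl-2,2-dimethyl-1,3-dioxolane-4-carboxylate
Conditions: (COCl)2, DMSO, CH2Cl2, −78 °C; Et3N, −78 → 0 °C
Reagents that add atoms: none
Why: Swern oxidation with a non-aqueous work-up suits this hydrate-prone α-alkoxy aldehyde, which is used crude at once so that the trans-dioxolane is kept.

Step 3
Reactants: 4 1-bromotridecane
Product: 5 tridecyl(triphenyl)phosphonium bromide
Conditions: PPh3, MeCN, reflux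
Reagents that add atoms: triphenylphosphine, c1ccc(cc1)P(c1ccccc1)c1ccccc1
Why: SN2 quaternisation of a primary bromide by the phosphine is the standard preparation of a Wittig salt.

Step 4
Reactants: 3 methyl (4R,5R)-5-formyl-2,2-dimethyl-1,3-dioxolane-4-carboxylate; 5 tridecyl(triphenyl)phosphonium bromide
Product: 7 methyl (4R,5S)-2,2-dimethyl-5-[(Z)-tetradec-1-enyl]-1,3-dioxolane-4-carboxylate, via tridecylidenetriphenylphosphorane 6 (not isolated)
Conditions: 5, NaN(SiMe3)2, THF, 0 °C; then 3, −78 °C → rt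
Reagents that add atoms: none
Why: Wittig olefination, in which the non-stabilised ylide attacks the aldehyde far faster than the ester at low temperature and should give mainly the Z alkene, whose geometry is erased in step 5.

Step 5
Reactants: 7 methyl (4R,5S)-2,2-dimethyl-5-[(Z)-tetradec-1-enyl]-1,3-dioxolane-4-carboxylate
Product: 8 methyl (4R,5S)-2,2-dimethyl-5-tetradecyl-1,3-dioxolane-4-carboxylate
Conditions: H2 (1 atm), Pd/C, EtOAc, rt
Reagents that add atoms: none
Why: Catalytic hydrogenation of the disubstituted alkene leaves ester and ketal untouched, and the neutral solvent limits hydrogenolysis of the allylic C–O bond.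

Step 6
Reactants: 8 methyl (4R,5S)-2,2-dimethyl-5-tetradecyl-1,3-dioxolane-4-carboxylate; 9 acrolein
Product: 11 methyl (4S,5S)-4-(1-hydroxyprop-2-enyl)-2,2-dimethyl-5-tetradecyl-1,3-dioxolane-4-carboxylate, via lithium ester enolate 10 (not isolated)
Conditions: LiN(i-Pr)2, THF, −78 °C; 9, −78 °C; AcOH, −78 °C
Reagents that add atoms: none
Why: Aldol addition of a lithium ester enolate, which adds 1,2 to the enal under kinetic conditions; acrolein should approach the planar dioxolane enolate on the face anti to the neighbouring tetradecyl group, which sets C5 with the new arm trans to the chain, and the cold acidic quench forestalls retro-aldol and β-elimination of the ring oxygen.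

Step 7
Reactants: 11 methyl (4S,5S)-4-(1-hydroxyprop-2-enyl)-2,2-dimethyl-5-tetradecyl-1,3-dioxolane-4-carboxylate
Product: 12 methyl (4R,5S)-2,2-dimethyl-5-tetradecyl-4-[1-(triethylsilyloxy)prop-2-enyl]-1,3-dioxolane-4-carboxylate
Conditions: Et3SiOTf, 2,6-lutidine, CH2Cl2, −78 → 0 °C
Reagents that add atoms: triethylsilyl trifluoromethanesulfonate, CC[Si](CC)(CC)OS(=O)(=O)C(F)(F)F
Why: Silyl triflate silylation with a hindered pyridine base caps the congested aldol hydroxyl without generating an alkoxide that could revert the aldol, and the labile TES ether marks this arm as the one to be unmasked and oxidised.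

Step 8
Reactants: 12 methyl (4R,5S)-2,2-dimethyl-5-tetradecyl-4-[1-(triethylsilyloxy)prop-2-enyl]-1,3-dioxolane-4-carboxylate
Product: 13 (4R,5S)-2,2-dimethyl-5-tetradecyl-4-[1-(triethylsilyloxy)prop-2-enyl]-1,3-dioxolane-4-carbaldehyde
Conditions: i-Bu2AlH, CH2Cl2, −78 °C; MeOH, then aq. KNaC4H4O6
Reagents that add atoms: none
Why: Partial ester reduction with diisobutylaluminium hydride, in which the α-alkoxy group chelates aluminium in the tetrahedral intermediate so that it survives at −78 °C and releases the aldehyde only on work-up; the quaternary α-carbon cannot epimerise.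

Step 9
Reactants: 13 (4R,5S)-2,2-dimethyl-5-tetradecyl-4-[1-(triethylsilyloxy)prop-2-enyl]-1,3-dioxolane-4-carbaldehyde; 14 vinylmagnesium bromide
Product: 15 (1S)-1-[(4R,5S)-2,2-dimethyl-5-tetradecyl-4-[1-(triethylsilyloxy)prop-2-enyl]-1,3-dioxolan-4-yl]prop-2-en-1-ol
Conditions: CH2=CHMgBr, THF, −78 °C; aq. NH4Cl at −78 °C
Reagents that add atoms: none
Why: Grignard 1,2-addition under polar Felkin–Anh control: with the ring C5–O bond anti to the incoming vinyl group and the approach past the tied-back ring carbon C1′ and not past the branched silyloxyallyl arm, the Si face of the aldehyde is attacked and the 4S carbinol should predominate, the cold quench guarding against silyl migration between the two oxygens.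

Step 10
Reactants: 15 (1S)-1-[(4R,5S)-2,2-dimethyl-5-tetradecyl-4-[1-(triethylsilyloxy)prop-2-enyl]-1,3-dioxolan-4-yl]prop-2-en-1-ol
Product: 16 (4R,5S)-2,2-dimethyl-5-tetradecyl-4-[1-(triethylsilyloxy)prop-2-enyl]-4-[(1S)-1-(triisopropylsilyloxy)prop-2-enyl]-1,3-dioxolane
Conditions: i-Pr3SiOTf, 2,6-lutidine, CH2Cl2, 0 °C → rt
Reagents that add atoms: triisopropylsilyl trifluoromethanesulfonate, CC(C)[Si](C(C)C)(C(C)C)OS(=O)(=O)C(F)(F)F
Why: Silyl triflate silylation of the hindered allylic alcohol; the triisopropylsilyl ether is chosen because it must outlast both the selective TES cleavage of step 11 and the acidic ketal hydrolysis of step 14.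

Step 11
Reactants: 16 (4R,5S)-2,2-dimethyl-5-tetradecyl-4-[1-(triethylsilyloxy)prop-2-enyl]-4-[(1S)-1-(triisopropylsilyloxy)prop-2-enyl]-1,3-dioxolane
Product: 17 1-[(4S,5S)-2,2-dimethyl-5-tetradecyl-4-[(1S)-1-(triisopropylsilyloxy)prop-2-enyl]-1,3-dioxolan-4-yl]prop-2-en-1-ol
Conditions: HF·pyridine, pyridine, THF, 0 °C
Reagents that add atoms: none
Why: Selective fluoride desilylation, the triethylsilyl ether being cleaved orders of magnitude faster than the triisopropylsilyl ether while buffered HF leaves the ketal intact.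

Step 12
Reactants: 17 1-[(4S,5S)-2,2-dimethyl-5-tetradecyl-4-[(1S)-1-(triisopropylsilyloxy)prop-2-enyl]-1,3-dioxolan-4-yl]prop-2-en-1-ol
Product: 18 1-[(4S,5S)-2,2-dimethyl-5-tetradecyl-4-[(1S)-1-(triisopropylsilyloxy)prop-2-enyl]-1,3-dioxolan-4-yl]prop-2-en-1-one
Conditions: Dess–Martin periodinane, CH2Cl2, 0 °C → rt
Reagents that add atoms: none
Why: Dess–Martin oxidation of the allylic alcohol converges both carbinol epimers on one vinyl ketone, which cannot enolise towards the quaternary C5 and is taken on promptly.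

Step 13
Reactants: 18 1-[(4S,5S)-2,2-dimethyl-5-tetradecyl-4-[(1S)-1-(triisopropylsilyloxy)prop-2-enyl]-1,3-dioxolan-4-yl]prop-2-en-1-one
Product: 19 (4S,5S,9S)-2,2-dimethyl-4-tetradecyl-9-(triisopropylsilyloxy)-1,3-dioxaspiro[4.4]non-7-en-6-one
Conditions: second-generation Grubbs catalyst RuCl2(=CHPh)(H2IMes)(PCy3) (5 mol%), degassed CH2Cl2 (0.005 M), 40 °C
Reagents that add atoms: none
Why: Ring-closing olefin metathesis, the closest known type being closure of a vinyl ketone onto an allylic ether to give a 4-oxycyclopent-2-enone: the ruthenium alkylidene exchanges onto the more electron-rich allylic ether alkene by [2+2] and retro-[2+2], then adds across the vinyl ketone to a ruthenacyclobutane that collapses to the C2=C3 bond and Ru=CH2, which carries the chain with loss of ethylene. The one ring formed, the cyclopentenone, closes by joining the two terminal alkene carbons of a 1,6-diene (C2 and C3), the new double bond lying inside the five-membered ring. No stereocentre is formed; C1′, C5 and C4 pass through unchanged, and the fully substituted C5 cannot epimerise beside the ketone. The step needs chemoselectivity for cyclisation over cross-metathesis, oligomerisation of the vinyl ketone and alkene migration. The quaternary C5 with its spiro dioxolane holds both vinyl groups close (Thorpe–Ingold effect), five-membered closure is fast, and high dilution suppresses the intermolecular paths. The enone appears directly at its final oxidation level and escape of ethylene makes the closure irreversible.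

Step 14
Reactants: 19 (4S,5S,9S)-2,2-dimethyl-4-tetradecyl-9-(triisopropylsilyloxy)-1,3-dioxaspiro[4.4]non-7-en-6-one
Product: 20 (4S,5S)-5-hydroxy-5-[(1S)-1-hydroxypentadecyl]-4-(triisopropylsilyloxy)cyclopent-2-en-1-one
Conditions: CF3CO2H/H2O (9:1), 0 °C → rt
Reagents that add atoms: none
Why: Acid-catalysed ketal hydrolysis frees the C1′/C5 diol while the hindered triisopropylsilyl ether, far more acid-stable than the isopropylidene ketal, should stay on O4, and acid avoids the base-induced retro-aldol cleavage of C5–C1′.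

Step 15
Reactants: 20 (4S,5S)-5-hydroxy-5-[(1S)-1-hydroxypentadecyl]-4-(triisopropylsilyloxy)cyclopent-2-en-1-one
Product: 21 (1S)-1-[(1S,5S)-1-hydroxy-2-oxo-5-(triisopropylsilyloxy)cyclopent-3-en-1-yl]pentadecyl acetate
Conditions: Ac2O, pyridine, DMAP (cat.), CH2Cl2, 0 °C
Reagents that add atoms: acetic anhydride, CC(=O)OC(C)=O
Why: Amine-catalysed acylation takes the secondary C1′ hydroxyl and leaves the tertiary α-ketol hydroxyl at C5, which does not acylate under these mild conditions, while O4 is still silylated.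

Step 16
Reactants: 21 (1S)-1-[(1S,5S)-1-hydroxy-2-oxo-5-(triisopropylsilyloxy)cyclopent-3-en-1-yl]pentadecyl acetate
Product: 22 (1S)-1-[(1R,5S)-1,5-dihydroxy-2-oxocyclopent-3-en-1-yl]pentadecyl acetate
Conditions: HF·pyridine, THF, 0 °C → rt
Reagents that add atoms: none
Why: Fluoride desilylation under mildly acidic conditions releases the C4 hydroxyl without the acetyl migration or enone degradation that a basic fluoride source could cause.

Compound list
1 | dimethyl (4R,5R)-2,2-dimethyl-1,3-dioxolane-4,5-dicarboxylate (dimethyl 2,3-O-isopropylidene-L-tartrate) | COC(=O)[C@@H]1OC(C)(C)O[C@H]1C(=O)OC | starting material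
2 | methyl (4R,5S)-5-(hydroxymethyl)-2,2-dimethyl-1,3-dioxolane-4-carboxylate | OC[C@@H]1OC(C)(C)O[C@H]1C(=O)OC | intermediate
3 | methyl (4R,5R)-5-formyl-2,2-dimethyl-1,3-dioxolane-4-carboxylate | O=C[C@@H]1OC(C)(C)O[C@H]1C(=O)OC | intermediate
4 | 1-bromotridecane | CCCCCCCCCCCCCBr | starting material
5 | tridecyl(triphenyl)phosphonium bromide | CCCCCCCCCCCCC[P+](c1ccccc1)(c1ccccc1)c1ccccc1.[Br-] | intermediate
6 | tridecylidenetriphenylphosphorane (ylide, not isolated) | CCCCCCCCCCCCC=P(c1ccccc1)(c1ccccc1)c1ccccc1 | intermediate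
7 | methyl (4R,5S)-2,2-dimethyl-5-[(Z)-tetradec-1-enyl]-1,3-dioxolane-4-carboxylate (Z isomer expected to predominate) | CCCCCCCCCCCC/C=C\[C@@H]1OC(C)(C)O[C@H]1C(=O)OC | intermediate
8 | methyl (4R,5S)-2,2-dimethyl-5-tetradecyl-1,3-dioxolane-4-carboxylate | CCCCCCCCCCCCCC[C@@H]1OC(C)(C)O[C@H]1C(=O)OC | intermediate
9 | acrolein | C=CC=O | starting material
10 | lithium ester enolate of 8, lithium 1-methoxy-1-[(5S)-2,2-dimethyl-5-tetradecyl-1,3-dioxolan-4-ylidene]methanolate (not isolated) | CCCCCCCCCCCCCC[C@@H]1OC(C)(C)OC1=C(OC)O[Li] | intermediate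
11 | methyl (4S,5S)-4-(1-hydroxyprop-2-enyl)-2,2-dimethyl-5-tetradecyl-1,3-dioxolane-4-carboxylate (new arm trans to tetradecyl; carbinol epimers) | CCCCCCCCCCCCCC[C@@H]1OC(C)(C)O[C@]1(C(O)C=C)C(=O)OC | intermediate
12 | methyl (4R,5S)-2,2-dimethyl-5-tetradecyl-4-[1-(triethylsilyloxy)prop-2-enyl]-1,3-dioxolane-4-carboxylate | CCCCCCCCCCCCCC[C@@H]1OC(C)(C)O[C@]1(C(O[Si](CC)(CC)CC)C=C)C(=O)OC | intermediate
13 | (4R,5S)-2,2-dimethyl-5-tetradecyl-4-[1-(triethylsilyloxy)prop-2-enyl]-1,3-dioxolane-4-carbaldehyde | CCCCCCCCCCCCCC[C@@H]1OC(C)(C)O[C@]1(C(O[Si](CC)(CC)CC)C=C)C=O | intermediate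
14 | vinylmagnesium bromide | C=C[Mg]Br | starting material
15 | (1S)-1-[(4R,5S)-2,2-dimethyl-5-tetradecyl-4-[1-(triethylsilyloxy)prop-2-enyl]-1,3-dioxolan-4-yl]prop-2-en-1-ol | CCCCCCCCCCCCCC[C@@H]1OC(C)(C)O[C@]1(C(O[Si](CC)(CC)CC)C=C)[C@@H](O)C=C | intermediate
16 | (4R,5S)-2,2-dimethyl-5-tetradecyl-4-[1-(triethylsilyloxy)prop-2-enyl]-4-[(1S)-1-(triisopropylsilyloxy)prop-2-enyl]-1,3-dioxolane | CCCCCCCCCCCCCC[C@@H]1OC(C)(C)O[C@]1(C(O[Si](CC)(CC)CC)C=C)[C@@H](O[Si](C(C)C)(C(C)C)C(C)C)C=C | intermediate
17 | 1-[(4S,5S)-2,2-dimethyl-5-tetradecyl-4-[(1S)-1-(triisopropylsilyloxy)prop-2-enyl]-1,3-dioxolan-4-yl]prop-2-en-1-ol | CCCCCCCCCCCCCC[C@@H]1OC(C)(C)O[C@]1(C(O)C=C)[C@@H](O[Si](C(C)C)(C(C)C)C(C)C)C=C | intermediate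
18 | 1-[(4S,5S)-2,2-dimethyl-5-tetradecyl-4-[(1S)-1-(triisopropylsilyloxy)prop-2-enyl]-1,3-dioxolan-4-yl]prop-2-en-1-one (metathesis precursor) | CCCCCCCCCCCCCC[C@@H]1OC(C)(C)O[C@]1(C(=O)C=C)[C@@H](O[Si](C(C)C)(C(C)C)C(C)C)C=C | intermediate
19 | (4S,5S,9S)-2,2-dimethyl-4-tetradecyl-9-(triisopropylsilyloxy)-1,3-dioxaspiro[4.4]non-7-en-6-one (metathesis product) | CCCCCCCCCCCCCC[C@@H]1OC(C)(C)O[C@@]12C(=O)C=C[C@@H]2O[Si](C(C)C)(C(C)C)C(C)C | intermediate
20 | (4S,5S)-5-hydroxy-5-[(1S)-1-hydroxypentadecyl]-4-(triisopropylsilyloxy)cyclopent-2-en-1-one | CCCCCCCCCCCCCC[C@H](O)[C@@]1(O)C(=O)C=C[C@@H]1O[Si](C(C)C)(C(C)C)C(C)C | intermediate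
21 | (1S)-1-[(1S,5S)-1-hydroxy-2-oxo-5-(triisopropylsilyloxy)cyclopent-3-en-1-yl]pentadecyl acetate | CCCCCCCCCCCCCC[C@H](OC(C)=O)[C@@]1(O)C(=O)C=C[C@@H]1O[Si](C(C)C)(C(C)C)C(C)C | intermediate
22 | (1S)-1-[(1R,5S)-1,5-dihydroxy-2-oxocyclopent-3-en-1-yl]pentadecyl acetate | CCCCCCCCCCCCCC[C@H](OC(C)=O)[C@@]1(O)C(=O)C=C[C@@H]1O | target

Total step count: 16. Longest linear sequence: 15 steps (steps 1, 2 and 4 to 16; step 3 is a one-step side branch).

Steps most likely to fail

Step 9. Facial selectivity in the vinyl addition may be poor or reversed, because Felkin and chelate transition states lead to opposite C4 epimers and the two α-substituents on C5 differ little in size; silyl migration between O1 and O4 is a lesser hazard. The fallback sets C4 under reagent control. It sets out from aldehyde 13: LiC≡CSiMe3 in THF at −78 °C should give the silylated propargylic alcohol F4 as an epimer mixture, which Dess–Martin periodinane oxidises to the ynone F5. Asymmetric transfer hydrogenation (RuCl(p-cymene)(TsDPEN), HCO2H–Et3N, using the catalyst enantiomer that delivers the 4S carbinol) should give the single (S)-propargylic alcohol F6, in which the slim alkyne is differentiated from the quaternary carbon. K2CO3 in MeOH removes the C-silyl group to give the terminal alkyne F7. Semi-hydrogenation (H2, Pd/CaCO3 poisoned with Pb(OAc)2, quinoline, stopped after one equivalent) then rejoins the route at 15.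

Step 6. The lithium enolate may fragment by β-elimination of the ring oxygen, the aldolate may revert or acrolein may be attacked in conjugate fashion, and the facial preference at C5 may be eroded in a fast, reversible addition. The fallback replaces the aldol by an irreversible alkylation and builds the carbinol afterwards. It sets out from ester 8: the enolate 10 is alkylated with benzyl chloromethyl ether at −78 °C, anti to the tetradecyl group, to give the benzyloxymethyl ester F1. Hydrogenolysis (H2, Pd/C) gives the hydroxymethyl ester F2, and Swern oxidation gives the formyl ester F3. Addition of CH2=CHMgBr at −78 °C, which takes the aldehyde in preference to the hindered ester, rejoins the route at 11.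

Step 13. Chelation of the ketone oxygen to the ruthenium alkylidene formed at the allylic ether terminus may stall the catalyst, and the electron-poor vinyl ketone may oligomerise or undergo cross-metathesis before the ring closes. The fallback closes the same C2=C3 bond one oxidation level lower. It sets out from allylic alcohol 17, which is cyclised with the same catalyst (RuCl2(=CHPh)(H2IMes)(PCy3), dilute CH2Cl2, 40 °C) to the spiro cyclopentenol F8. Oxidation of this ring allylic alcohol (MnO2 or Dess–Martin periodinane) rejoins the route at 19.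

Further compounds
F1 | step 6 | methyl (4S,5S)-4-(benzyloxymethyl)-2,2-dimethyl-5-tetradecyl-1,3-dioxolane-4-carboxylate | CCCCCCCCCCCCCC[C@@H]1OC(C)(C)O[C@]1(COCc2ccccc2)C(=O)OC
F2 | step 6 | methyl (4S,5S)-4-(hydroxymethyl)-2,2-dimethyl-5-tetradecyl-1,3-dioxolane-4-carboxylate | CCCCCCCCCCCCCC[C@@H]1OC(C)(C)O[C@]1(CO)C(=O)OC
F3 | step 6 | methyl (4R,5S)-4-formyl-2,2-dimethyl-5-tetradecyl-1,3-dioxolane-4-carboxylate | CCCCCCCCCCCCCC[C@@H]1OC(C)(C)O[C@]1(C=O)C(=O)OC
F4 | step 9 | 1-[(4R,5S)-2,2-dimethyl-5-tetradecyl-4-[1-(triethylsilyloxy)prop-2-enyl]-1,3-dioxolan-4-yl]-3-(trimethylsilyl)prop-2-yn-1-ol (carbinol epimers) | CCCCCCCCCCCCCC[C@@H]1OC(C)(C)O[C@]1(C(O[Si](CC)(CC)CC)C=C)C(O)C#C[Si](C)(C)C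
F5 | step 9 | 1-[(4R,5S)-2,2-dimethyl-5-tetradecyl-4-[1-(triethylsilyloxy)prop-2-enyl]-1,3-dioxolan-4-yl]-3-(trimethylsilyl)prop-2-yn-1-one | CCCCCCCCCCCCCC[C@@H]1OC(C)(C)O[C@]1(C(O[Si](CC)(CC)CC)C=C)C(=O)C#C[Si](C)(C)C
F6 | step 9 | (1S)-1-[(4R,5S)-2,2-dimethyl-5-tetradecyl-4-[1-(triethylsilyloxy)prop-2-enyl]-1,3-dioxolan-4-yl]-3-(trimethylsilyl)prop-2-yn-1-ol | CCCCCCCCCCCCCC[C@@H]1OC(C)(C)O[C@]1(C(O[Si](CC)(CC)CC)C=C)[C@@H](O)C#C[Si](C)(C)C
F7 | step 9 | (1S)-1-[(4R,5S)-2,2-dimethyl-5-tetradecyl-4-[1-(triethylsilyloxy)prop-2-enyl]-1,3-dioxolan-4-yl]prop-2-yn-1-ol | CCCCCCCCCCCCCC[C@@H]1OC(C)(C)O[C@]1(C(O[Si](CC)(CC)CC)C=C)[C@@H](O)C#C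
F8 | step 13 | (4S,5S,9S)-2,2-dimethyl-4-tetradecyl-9-(triisopropylsilyloxy)-1,3-dioxaspiro[4.4]non-7-en-6-ol (C6 epimers) | CCCCCCCCCCCCCC[C@@H]1OC(C)(C)O[C@@]12C(O)C=C[C@@H]2O[Si](C(C)C)(C(C)C)C(C)C
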